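**Plan**
1. Retrosynthesis: cut C6–prenyl first (dearomative Tsuji–Trost allylation, the last C–C bond), then C6–CH2 (Negishi union of a chromanone aryl iodide with a cyclobutylmethylzinc), then the cyclobutane bond C2'–C3' (isopropenyl-bearing CH to C(CH3)2), and in the core the chromanone ring and the aryl–CH(propyl) bond. Locants: chromanone O1–C8a; cyclobutane C1' (CH2 link), C2' (isopropenyl), C3' (gem-dimethyl), C4'.
2. Enabling feature: C2' carries an exocyclic sp2 carbon and sits next to the quaternary C3'. Joining C2' and C3' through that carbon as a ketone gives a 5-diazo-2,2-dimethylcyclopentanone: the quaternary carbon is the only group that can migrate and the only enolisable α-carbon takes the diazo group. A Wolff ring contraction then forms C2'–C3' and leaves the former carbonyl carbon as the handle for the isopropenyl group.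
3. Forward order: cyclopentenone, conjugate vinylation, diazo ketone, ring contraction (cyclobutane), methyl ketone, hydroxymethyl and isopropenyl, iodide. Separately: phenol plus hexenal to the dihydrocoumarin, C8 acylation, lactone-to-chromanone switch, 6-iodo diacetate. Then union, prenylation at C6 (the ring is dearomatised last), saponification.
4. Stereochemistry: C1' from the rhodium/(R)-BINAP conjugate addition; C2' by thermodynamic trans equilibration of the methyl ketone; side-chain C3 from iminium catalysis; C6 from the chiral palladium catalyst.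

Key step: step 4

Assumption: the facial sense of the ligand in step 17 cannot be derived from the remote stereocentres; the enantiomer that proves to give 30 is used.

Step 1
Reactants: 1 2,2-dimethylcyclopentan-1-one
Product: 2 5,5-dimethylcyclopent-2-en-1-one
Conditions: IBX (1.5 equiv), DMSO/toluene, 70 °C
Reagents that add atoms: none
Why: IBX-mediated α,β-dehydrogenation of a ketone proceeds through the enol and can only enter on the unsubstituted α-carbon because the other one is quaternary.

Step 2
Reactants: 2 5,5-dimethylcyclopent-2-en-1-one; 3 potassium vinyltrifluoroborate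
Product: 4 (4R)-4-ethenyl-2,2-dimethylcyclopentan-1-one
Conditions: [Rh(cod)2]PF6 (3 mol %), (R)-BINAP (3.3 mol %), toluene/H2O 4:1, 100 °C
Reagents that add atoms: none
Why: Rhodium-catalysed asymmetric 1,4-addition of an alkenylboron reagent (Hayashi–Miyaura reaction), in which (R)-BINAP should give the (4R) ketone by analogy with cyclopent-2-enone, where (S)-BINAP gives (S)-3-substituted cyclopentanones; this centre is the sole source of the absolute configuration of the cyclobutane.

Step 3
Reactants: 4 (4R)-4-ethenyl-2,2-dimethylcyclopentan-1-one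
Product: 6 (4S)-5-diazo-4-ethenyl-2,2-dimethylcyclopentan-1-one, via trifluoroacetyl ketone 5 (not isolated)
Conditions: LiN(SiMe3)2, THF, −78 °C, then CF3CO2CH2CF3; aqueous HCl wash, crude carried on; then 4-acetamidobenzenesulfonyl azide, Et3N, H2O (1 equiv), MeCN, rt
Reagents that add atoms: 4-acetamidobenzenesulfonyl azide, CC(=O)Nc1ccc(cc1)S(=O)(=O)N=[N+]=[N-]
Why: Detrifluoroacetylative (Regitz-type) diazo transfer, in which the single enolisable α-carbon is trifluoroacetylated and then exchanges the activating acyl group for the diazo group on reaction with the sulfonyl azide.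

Step 4
Reactants: 6 (4S)-5-diazo-4-ethenyl-2,2-dimethylcyclopentan-1-one
Product: 8 (4S)-4-ethenyl-N-methoxy-N,2,2-trimethylcyclobutane-1-carboxamide (both C1 epimers), via ketene 7 (not isolated)
Conditions: hν (350–365 nm), MeNHOMe (3 equiv), THF, rt
Reagents that add atoms: N,O-dimethylhydroxylamine, CNOC
Why: Irradiation expels N2 and the fully substituted C(CH3)2 carbon migrates with its bonding pair from the carbonyl carbon to the diazo carbon (Wolff rearrangement, concerted from the ring-enforced s-cis diazo ketone or through the singlet α-oxo carbene), so the bond between the future isopropenyl-bearing carbon and the gem-dimethyl carbon forms while the carbonyl carbon leaves the ring as a ketene, which the amine captures as the Weinreb amide. The closest known reaction type is the photochemical Wolff ring contraction of 2-diazocyclopentanones with a quaternary α'-carbon to 2,2-dimethylcyclobutanecarboxylic acid derivatives. The cyclobutane is closed by ring contraction, a suprafacial 1,2-shift of the migrating carbon onto the adjacent carbenic centre, not by an exo or endo closure of an open chain. The one new stereocentre, the amide-bearing ring carbon, arises by protonation of the amide enol and is not controlled here; it is set trans in step 5, while the vinyl-bearing centre is untouched because it is neither the migrating nor the carbenic carbon. The step needs ring contraction to win over the 1,2-hydride shift to an enone, which photolysis at ambient temperature with a good ketene trap should secure, and the site of the diazo group is unambiguous because the other α-carbon is quaternary.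

Step 5
Reactants: 8 (4S)-4-ethenyl-N-methoxy-N,2,2-trimethylcyclobutane-1-carboxamide (both C1 epimers)
Product: 9 1-[(1S,4S)-4-ethenyl-2,2-dimethylcyclobutyl]ethan-1-one
Conditions: MeMgBr (1.5 equiv), THF, 0 °C; aqueous work-up; then NaOMe (0.2 equiv), MeOH, rt
Reagents that add atoms: methylmagnesium bromide, C[Mg]Br
Why: Weinreb ketone synthesis (the magnesium chelate prevents over-addition) followed by base equilibration through the enolate, which should place the acetyl group trans to the vinyl group as the more stable 1,2-disubstituted cyclobutane, the vinyl-bearing centre being β to the carbonyl and unable to epimerise.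

Step 6
Reactants: 9 1-[(1S,4S)-4-ethenyl-2,2-dimethylcyclobutyl]ethan-1-one
Product: 11 1-[(1S,4R)-4-(hydroxymethyl)-2,2-dimethylcyclobutyl]ethan-1-one, via keto aldehyde 10 (not isolated)
Conditions: O3, CH2Cl2/MeOH 4:1, −78 °C; Me2S, −78 °C to rt; then NaBH4 (0.5 equiv), −78 °C
Reagents that add atoms: ozone, O=[O+][O-]
Why: Ozonolysis of the monosubstituted alkene with reductive work-up and chemoselective low-temperature borohydride reduction, the aldehyde being reduced much faster than the hindered methyl ketone so that the epimerisable aldehyde is never stored.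

Step 7
Reactants: 11 1-[(1S,4R)-4-(hydroxymethyl)-2,2-dimethylcyclobutyl]ethan-1-one
Product: 12 [(1R,2R)-3,3-dimethyl-2-(prop-1-en-2-yl)cyclobutyl]methanol
Conditions: Ph3PCH3Br (3 equiv), KOt-Bu (2.9 equiv), THF, 0 °C to rt
Reagents that add atoms: methyltriphenylphosphonium bromide, C[P+](c1ccccc1)(c1ccccc1)c1ccccc1.[Br-]
Why: Wittig methylenation of the methyl ketone with excess ylide (which also carries the free hydroxyl as its alkoxide), any enolisation returning the thermodynamically preferred trans isomer.

Step 8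
Reactants: 12 [(1R,2R)-3,3-dimethyl-2-(prop-1-en-2-yl)cyclobutyl]methanol
Product: 13 (1R,2R)-1-(iodomethyl)-3,3-dimethyl-2-(prop-1-en-2-yl)cyclobutane
Conditions: PPh3, I2, imidazole, CH2Cl2, 0 °C to rt, dark
Reagents that add atoms: iodine, II
Why: Appel-type iodination replaces the primary hydroxyl by SN2 displacement of the oxyphosphonium group, with no cationic intermediate that could trigger a cyclobutylcarbinyl rearrangement.

Step 9
Reactants: 14 3,5-bis(benzyloxy)phenol; 15 (E)-hex-2-enal
Product: 17 (4R)-5,7-bis(benzyloxy)-4-propyl-3,4-dihydro-2H-1-benzopyran-2-one, via lactol 16 (not isolated)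
Conditions: (S)-α,α-diphenylprolinol trimethylsilyl ether (20 mol %), PhCO2H (20 mol %), toluene, 0 °C; then PhI(OAc)2 (1.5 equiv), TEMPO (10 mol %), CH2Cl2, rt
Reagents that add atoms: none
Why: Iminium-catalysed Friedel–Crafts alkylation of the electron-rich phenol ortho to the free hydroxyl, which then closes the lactol, followed by oxoammonium oxidation to the lactone; the bulky group of the (S)-catalyst shields one face of the (E)-iminium ion so that the arene should add to give the (R) benzylic centre.

Step 10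
Reactants: 17 (4R)-5,7-bis(benzyloxy)-4-propyl-3,4-dihydro-2H-1-benzopyran-2-one; 18 3-methylbut-2-enoic acid
Product: 19 (4R)-5,7-bis(benzyloxy)-8-(3-methylbut-2-enoyl)-4-propyl-3,4-dihydro-2H-1-benzopyran-2-one
Conditions: (CF3CO)2O (2 equiv), H3PO4 (85 %, cat.), CH2Cl2, 0 °C to rt
Reagents that add atoms: none
Why: Friedel–Crafts acylation by the mixed trifluoroacetic anhydride, expected at C8 because C8 is ortho to one benzyloxy group and para to the other whereas C6 lies between two benzyloxy groups, the usual preference of 1,3-dialkoxybenzenes.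

Step 11
Reactants: 19 (4R)-5,7-bis(benzyloxy)-8-(3-methylbut-2-enoyl)-4-propyl-3,4-dihydro-2H-1-benzopyran-2-one
Product: 21 methyl (3R)-3-[5,7-bis(benzyloxy)-2,2-dimethyl-4-oxo-3,4-dihydro-2H-1-benzopyran-8-yl]hexanoate, via hydroxyaryl enone 20 (not isolated)
Conditions: NaOMe (0.5 equiv), MeOH/THF, 0 °C to rt
Reagents that add atoms: methanol, CO
Why: Methanolysis of the aryl ester (lactone) frees the only phenol in the molecule, which lies next to the enone and adds to it in a 6-endo oxa-Michael cyclisation, so the chromanone ether oxygen is fixed between the side-chain carbon and the acyl carbon.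

Step 12
Reactants: 21 methyl (3R)-3-[5,7-bis(benzyloxy)-2,2-dimethyl-4-oxo-3,4-dihydro-2H-1-benzopyran-8-yl]hexanoate
Product: 22 methyl (3R)-3-(5,7-dihydroxy-2,2-dimethyl-4-oxo-3,4-dihydro-2H-1-benzopyran-8-yl)hexanoate
Conditions: H2 (1 atm), 10 % Pd/C, EtOAc, rt
Reagents that add atoms: none
Why: Hydrogenolysis of the two benzyl ethers over palladium on carbon under neutral conditions, which should leave the aryl ketone, the ester and the benzylic stereocentre untouched.

Step 13
Reactants: 22 methyl (3R)-3-(5,7-dihydroxy-2,2-dimethyl-4-oxo-3,4-dihydro-2H-1-benzopyran-8-yl)hexanoate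
Product: 23 methyl (3R)-3-(5,7-dihydroxy-6-iodo-2,2-dimethyl-4-oxo-3,4-dihydro-2H-1-benzopyran-8-yl)hexanoate
Conditions: N-iodosuccinimide (1.05 equiv), MeCN, 0 °C
Reagents that add atoms: N-iodosuccinimide, O=C1CCC(=O)N1I
Why: Electrophilic aromatic iodination at C6, the only unsubstituted ring position, which is activated by two ortho hydroxyl groups.

Step 14
Reactants: 23 methyl (3R)-3-(5,7-dihydroxy-6-iodo-2,2-dimethyl-4-oxo-3,4-dihydro-2H-1-benzopyran-8-yl)hexanoate
Product: 24 methyl (3R)-3-[5,7-bis(acetyloxy)-6-iodo-2,2-dimethyl-4-oxo-3,4-dihydro-2H-1-benzopyran-8-yl]hexanoate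
Conditions: Ac2O, pyridine, DMAP (cat.), CH2Cl2, rt
Reagents that add atoms: acetic anhydride, CC(=O)OC(C)=O
Why: DMAP-catalysed acetylation masks both acidic phenols (including the hydrogen-bonded 5-OH) so that they cannot protonate the organozinc reagent, and makes the aryl iodide less electron-rich for oxidative addition.

Step 15
Reactants: 13 (1R,2R)-1-(iodomethyl)-3,3-dimethyl-2-(prop-1-en-2-yl)cyclobutane; 24 methyl (3R)-3-[5,7-bis(acetyloxy)-6-iodo-2,2-dimethyl-4-oxo-3,4-dihydro-2H-1-benzopyran-8-yl]hexanoate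
Product: 27 methyl (3R)-3-[5,7-bis(acetyloxy)-6-{[(1S,2R)-3,3-dimethyl-2-(prop-1-en-2-yl)cyclobutyl]methyl}-2,2-dimethyl-4-oxo-3,4-dihydro-2H-1-benzopyran-8-yl]hexanoate, via alkyllithium 25 (not isolated), via alkylzinc chloride 26 (not isolated)
Conditions: 13, t-BuLi (2.1 equiv), Et2O/pentane, −78 °C; ZnCl2 (1.1 equiv) in THF, −78 °C to rt; then 24, Pd(OAc)2 (5 mol %), SPhos (10 mol %), THF/NMP, 40 °C
Reagents that add atoms: none
Why: Negishi sp3–sp2 cross-coupling, in which polar iodine–lithium exchange at −78 °C and immediate transmetalation to zinc should outrun ring opening of the cyclobutylmethyl anion, the stereocentres are not at the metal-bearing carbon, and a bulky biarylphosphine palladium catalyst couples the primary alkylzinc with the doubly ortho-substituted aryl iodide in the presence of ketone and esters.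

Step 16
Reactants: 27 methyl (3R)-3-[5,7-bis(acetyloxy)-6-{[(1S,2R)-3,3-dimethyl-2-(prop-1-en-2-yl)cyclobutyl]methyl}-2,2-dimethyl-4-oxo-3,4-dihydro-2H-1-benzopyran-8-yl]hexanoate
Product: 28 methyl (3R)-3-[6-{[(1S,2R)-3,3-dimethyl-2-(prop-1-en-2-yl)cyclobutyl]methyl}-5,7-dihydroxy-2,2-dimethyl-4-oxo-3,4-dihydro-2H-1-benzopyran-8-yl]hexanoate
Conditions: K2CO3 (0.2 equiv), MeOH, 0 °C
Reagents that add atoms: none
Why: Base-catalysed transesterification removes the two aryl acetates while the alkyl methyl ester is degenerate in methanol, and the cold, brief treatment should avoid opening and reclosure of the chromanone ring.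

Step 17
Reactants: 28 methyl (3R)-3-[6-{[(1S,2R)-3,3-dimethyl-2-(prop-1-en-2-yl)cyclobutyl]methyl}-5,7-dihydroxy-2,2-dimethyl-4-oxo-3,4-dihydro-2H-1-benzopyran-8-yl]hexanoate; 29 3-methylbut-2-en-1-yl acetate
Product: 30 methyl (3R)-3-[(6R)-6-{[(1S,2R)-3,3-dimethyl-2-(prop-1-en-2-yl)cyclobutyl]methyl}-5-hydroxy-2,2-dimethyl-6-(3-methylbut-2-en-1-yl)-4,7-dioxo-3,4,6,7-tetrahydro-2H-1-benzopyran-8-yl]hexanoate
Conditions: Pd2(dba)3·CHCl3 (2.5 mol %), trans-DACH-phenyl bisphosphine ligand (7.5 mol %, the enantiomer that furnishes 6R), Et3N (1.5 equiv), toluene, 0 °C to rt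
Reagents that add atoms: none
Why: Tsuji–Trost allylation used as an alkylative dearomatisation, in which the π-prenyl palladium complex is attacked at its unsubstituted terminus by C6 (the carbon between the two hydroxyl-bearing carbons), O-allylation is reversible under zerovalent palladium, and the chiral ligand rather than the remote stereocentres is relied on to choose the face giving (6R), the C6 epimer being removable by chromatography.

Step 18
Reactants: 30 methyl (3R)-3-[(6R)-6-{[(1S,2R)-3,3-dimethyl-2-(prop-1-en-2-yl)cyclobutyl]methyl}-5-hydroxy-2,2-dimethyl-6-(3-methylbut-2-en-1-yl)-4,7-dioxo-3,4,6,7-tetrahydro-2H-1-benzopyran-8-yl]hexanoate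
Product: 31 (3R)-3-[(6R)-6-{[(1S,2R)-3,3-dimethyl-2-(prop-1-en-2-yl)cyclobutyl]methyl}-5-hydroxy-2,2-dimethyl-6-(3-methylbut-2-en-1-yl)-4,7-dioxo-3,4,6,7-tetrahydro-2H-1-benzopyran-8-yl]hexanoic acid
Conditions: LiOH·H2O (3 equiv), THF/MeOH/H2O, 0 °C to rt; then 1 M HCl to pH 3
Reagents that add atoms: lithium hydroxide, [Li+].[OH-]
Why: Saponification of the methyl ester, during which the dearomatised core is held as its stabilised enolate and no stereocentre is α to a carbonyl, the acid being released on acidification.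

**Compound list**
1 | 2,2-dimethylcyclopentan-1-one | CC1(C)CCCC1=O | starting material
2 | 5,5-dimethylcyclopent-2-en-1-one | CC1(C)CC=CC1=O | intermediate
3 | potassium vinyltrifluoroborate | C=C[B-](F)(F)F.[K+] | starting material
4 | (4R)-4-ethenyl-2,2-dimethylcyclopentan-1-one | O=C1C[C@H](C=C)CC1(C)C | intermediate
5 | (4S)-4-ethenyl-2,2-dimethyl-5-(trifluoroacetyl)cyclopentan-1-one | O=C1C(C(=O)C(F)(F)F)[C@H](C=C)CC1(C)C | intermediate
6 | (4S)-5-diazo-4-ethenyl-2,2-dimethylcyclopentan-1-one | O=C1C(=[N+]=[N-])[C@H](C=C)CC1(C)C | intermediate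
7 | [(4S)-4-ethenyl-2,2-dimethylcyclobutylidene]methanone (ketene) | O=C=C1[C@H](C=C)CC1(C)C | intermediate
8 | (4S)-4-ethenyl-N-methoxy-N,2,2-trimethylcyclobutane-1-carboxamide (both C1 epimers) | CON(C)C(=O)C1[C@H](C=C)CC1(C)C | intermediate
9 | 1-[(1S,4S)-4-ethenyl-2,2-dimethylcyclobutyl]ethan-1-one | CC(=O)[C@H]1[C@H](C=C)CC1(C)C | intermediate
10 | (1R,2S)-2-acetyl-3,3-dimethylcyclobutane-1-carbaldehyde | CC(=O)[C@H]1[C@H](C=O)CC1(C)C | intermediate
11 | 1-[(1S,4R)-4-(hydroxymethyl)-2,2-dimethylcyclobutyl]ethan-1-one | CC(=O)[C@H]1[C@H](CO)CC1(C)C | intermediate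
12 | [(1R,2R)-3,3-dimethyl-2-(prop-1-en-2-yl)cyclobutyl]methanol | C=C(C)[C@H]1[C@H](CO)CC1(C)C | intermediate
13 | (1R,2R)-1-(iodomethyl)-3,3-dimethyl-2-(prop-1-en-2-yl)cyclobutane | C=C(C)[C@H]1[C@H](CI)CC1(C)C | intermediate
14 | 3,5-bis(benzyloxy)phenol | Oc1cc(OCc2ccccc2)cc(OCc2ccccc2)c1 | starting material
15 | (E)-hex-2-enal | CCC/C=C/C=O | starting material
16 | (4R)-5,7-bis(benzyloxy)-4-propyl-3,4-dihydro-2H-1-benzopyran-2-ol (lactol, both anomers) | OC1C[C@@H](CCC)c2c(OCc3ccccc3)cc(OCc3ccccc3)cc2O1 | intermediate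
17 | (4R)-5,7-bis(benzyloxy)-4-propyl-3,4-dihydro-2H-1-benzopyran-2-one | O=C1C[C@@H](CCC)c2c(OCc3ccccc3)cc(OCc3ccccc3)cc2O1 | intermediate
18 | 3-methylbut-2-enoic acid | CC(C)=CC(=O)O | starting material
19 | (4R)-5,7-bis(benzyloxy)-8-(3-methylbut-2-enoyl)-4-propyl-3,4-dihydro-2H-1-benzopyran-2-one | O=C1C[C@@H](CCC)c2c(OCc3ccccc3)cc(OCc3ccccc3)c(C(=O)C=C(C)C)c2O1 | intermediate
20 | methyl (3R)-3-[4,6-bis(benzyloxy)-2-hydroxy-3-(3-methylbut-2-enoyl)phenyl]hexanoate | COC(=O)C[C@@H](CCC)c1c(OCc2ccccc2)cc(OCc2ccccc2)c(C(=O)C=C(C)C)c1O | intermediate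
21 | methyl (3R)-3-[5,7-bis(benzyloxy)-2,2-dimethyl-4-oxo-3,4-dihydro-2H-1-benzopyran-8-yl]hexanoate | COC(=O)C[C@@H](CCC)c1c(OCc2ccccc2)cc(OCc2ccccc2)c2C(=O)CC(C)(C)Oc12 | intermediate
22 | methyl (3R)-3-(5,7-dihydroxy-2,2-dimethyl-4-oxo-3,4-dihydro-2H-1-benzopyran-8-yl)hexanoate | COC(=O)C[C@@H](CCC)c1c(O)cc(O)c2C(=O)CC(C)(C)Oc12 | intermediate
23 | methyl (3R)-3-(5,7-dihydroxy-6-iodo-2,2-dimethyl-4-oxo-3,4-dihydro-2H-1-benzopyran-8-yl)hexanoate | COC(=O)C[C@@H](CCC)c1c(O)c(I)c(O)c2C(=O)CC(C)(C)Oc12 | intermediate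
24 | methyl (3R)-3-[5,7-bis(acetyloxy)-6-iodo-2,2-dimethyl-4-oxo-3,4-dihydro-2H-1-benzopyran-8-yl]hexanoate | COC(=O)C[C@@H](CCC)c1c(OC(C)=O)c(I)c(OC(C)=O)c2C(=O)CC(C)(C)Oc12 | intermediate
25 | {[(1R,2R)-3,3-dimethyl-2-(prop-1-en-2-yl)cyclobutyl]methyl}lithium | C=C(C)[C@H]1[C@H](C[Li])CC1(C)C | intermediate
26 | chlorido{[(1R,2R)-3,3-dimethyl-2-(prop-1-en-2-yl)cyclobutyl]methyl}zinc | C=C(C)[C@H]1[C@H](C[Zn]Cl)CC1(C)C | intermediate
27 | methyl (3R)-3-[5,7-bis(acetyloxy)-6-{[(1S,2R)-3,3-dimethyl-2-(prop-1-en-2-yl)cyclobutyl]methyl}-2,2-dimethyl-4-oxo-3,4-dihydro-2H-1-benzopyran-8-yl]hexanoate | C=C(C)[C@H]1[C@H](Cc2c(OC(C)=O)c3C(=O)CC(C)(C)Oc3c([C@H](CCC)CC(=O)OC)c2OC(C)=O)CC1(C)C | intermediate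
28 | methyl (3R)-3-[6-{[(1S,2R)-3,3-dimethyl-2-(prop-1-en-2-yl)cyclobutyl]methyl}-5,7-dihydroxy-2,2-dimethyl-4-oxo-3,4-dihydro-2H-1-benzopyran-8-yl]hexanoate | C=C(C)[C@H]1[C@H](Cc2c(O)c3C(=O)CC(C)(C)Oc3c([C@H](CCC)CC(=O)OC)c2O)CC1(C)C | intermediate
29 | 3-methylbut-2-en-1-yl acetate (prenyl acetate) | CC(C)=CCOC(C)=O | starting material
30 | methyl (3R)-3-[(6R)-6-{[(1S,2R)-3,3-dimethyl-2-(prop-1-en-2-yl)cyclobutyl]methyl}-5-hydroxy-2,2-dimethyl-6-(3-methylbut-2-en-1-yl)-4,7-dioxo-3,4,6,7-tetrahydro-2H-1-benzopyran-8-yl]hexanoate | C=C(C)[C@H]1[C@H](C[C@]2(CC=C(C)C)C(=O)C([C@H](CCC)CC(=O)OC)=C3OC(C)(C)CC(=O)C3=C2O)CC1(C)C | intermediate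
31 | (3R)-3-[(6R)-6-{[(1S,2R)-3,3-dimethyl-2-(prop-1-en-2-yl)cyclobutyl]methyl}-5-hydroxy-2,2-dimethyl-6-(3-methylbut-2-en-1-yl)-4,7-dioxo-3,4,6,7-tetrahydro-2H-1-benzopyran-8-yl]hexanoic acid | C=C(C)[C@H]1[C@H](C[C@]2(CC=C(C)C)C(=O)C([C@H](CCC)CC(=O)O)=C3OC(C)(C)CC(=O)C3=C2O)CC1(C)C | target

**Count and risks**
Total steps: 18. Longest linear sequence: 12 (steps 1–8, then 15–18); the core branch is steps 9–14.

Most likely to fail:

Step 17. The catalyst may discriminate the two faces of C6 poorly, since the substrate stereocentres are remote, and material may leak to O-prenyl or C8-prenyl products. The fallback replaces π-allyl palladium chemistry by ion-pair control. Diphenol 28 is alkylated with prenyl bromide under solid–liquid phase-transfer conditions (CsOH·H2O, toluene/CH2Cl2, −40 °C) with a cinchona-alkaloid-derived quaternary ammonium catalyst; either pseudo-enantiomeric alkaloid series can be chosen to match the (6R) face. This is a known mode of enantioselective alkylative dearomatisation of acylphloroglucinols. It sets out from 28 and comes back at 30, and makes no new compound (F0).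

Step 15. The cyclobutylmethyl organometallic may open to an allyl-type metal species before coupling, or oxidative addition and transmetalation at the doubly ortho-substituted aryl iodide may be slow, leading to reduction of 24. The fallback forms the bond with the arene as the nucleophile. Alcohol 12 is oxidised (Dess–Martin periodinane, NaHCO3, CH2Cl2) to (1R,2R)-3,3-dimethyl-2-(prop-1-en-2-yl)cyclobutane-1-carbaldehyde F1. F1 is condensed with the iodine-free diphenol 22 (L-proline cat., CH2Cl2/EtOH, rt) to the ortho-quinone methide methyl (3R)-3-[6-{[(1S,2R)-3,3-dimethyl-2-(prop-1-en-2-yl)cyclobutyl]methylidene}-5-hydroxy-2,2-dimethyl-4,7-dioxo-3,4,6,7-tetrahydro-2H-1-benzopyran-8-yl]hexanoate F2, which is reduced in the same flask by diethyl 2,6-dimethyl-1,4-dihydropyridine-3,5-dicarboxylate. This is an organocatalytic Knoevenagel condensation and transfer hydrogenation, the reductive alkylation known for cyclic 1,3-dicarbonyl carbon acids. It sets out from 12 and 22, comes back at 28, and makes steps 13, 14 and 16 unnecessary. Epimerisation of F1 next to the aldehyde can only return the favoured trans isomer.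

Step 10. Acylation may occur at C6 instead of C8, or a benzyl ether may be lost under the acidic conditions. The fallback delivers the acyl group from the phenol oxygen. Lactone 17 is opened first (NaOMe, MeOH, 0 °C) to methyl (3R)-3-[2,4-bis(benzyloxy)-6-hydroxyphenyl]hexanoate F3. Its single free phenol is esterified at once (3-methylbut-2-enoyl chloride, Et3N, CH2Cl2, 0 °C) to methyl (3R)-3-{2,4-bis(benzyloxy)-6-[(3-methylbut-2-enoyl)oxy]phenyl}hexanoate F4. A photo-Fries rearrangement (hν 300 nm, benzene) then moves the acyl group to the only free ortho position; the para position lies between two benzyloxy groups. It sets out from 17 and comes back at 20, which closes to 21 under the conditions of step 11.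

Further compounds
F0 | step 17 | none | none
F1 | step 15 | (1R,2R)-3,3-dimethyl-2-(prop-1-en-2-yl)cyclobutane-1-carbaldehyde | C=C(C)[C@H]1[C@H](C=O)CC1(C)C
F2 | step 15 | methyl (3R)-3-[6-{[(1S,2R)-3,3-dimethyl-2-(prop-1-en-2-yl)cyclobutyl]methylidene}-5-hydroxy-2,2-dimethyl-4,7-dioxo-3,4,6,7-tetrahydro-2H-1-benzopyran-8-yl]hexanoate (alkene geometry not defined) | C=C(C)[C@H]1[C@H](C=C2C(=O)C([C@H](CCC)CC(=O)OC)=C3OC(C)(C)CC(=O)C3=C2O)CC1(C)C
F3 | step 10 | methyl (3R)-3-[2,4-bis(benzyloxy)-6-hydroxyphenyl]hexanoate | COC(=O)C[C@@H](CCC)c1c(O)cc(OCc2ccccc2)cc1OCc1ccccc1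
F4 | step 10 | methyl (3R)-3-{2,4-bis(benzyloxy)-6-[(3-methylbut-2-enoyl)oxy]phenyl}hexanoate | COC(=O)C[C@@H](CCC)c1c(OC(=O)C=C(C)C)cc(OCc2ccccc2)cc1OCc1ccccc1
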